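**Strategy.** Everything rests on closing the butenolide (ring B) last through its C4(sp2)–C5H2(sp3) bond. The feature exploited is that C5 hangs on the lactone oxygen O1. The O1–C5 unit is therefore installed beforehand as a tributylstannylmethyl ester, and C4 is activated as the (Z)-enol triflate of a β-keto ester. One intramolecular Stille coupling then joins C4 to C5 and should deliver the 4-alkyl-2(5H)-furanone with its C3=C4 double bond already in place. The open-chain precursor carries the finished trimethylcyclohexenone (ring A), made by B-alkyl Suzuki coupling, copper-catalysed asymmetric methyl addition with enolate methylation, and an oxidative enone transposition.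

Key step: step 12

Remark: ring A is the cyclohexenone and ring B the butenolide, numbered O1, C2(=O), C3H, C4, C5H2; in step 5 the sense of induction is assumed to follow that of unsubstituted cyclohex-2-enone, the antipodal ligand being taken otherwise.

**Route**

Step 1
Reactants: 1 geranyl bromide; 2 tert-butyl acetate
Product: 4 tert-butyl (4E)-5,9-dimethyldeca-4,8-dienoate, via lithium enolate of tert-butyl acetate 3 (not isolated)
Conditions: LiN(i-Pr)2, THF, −78 °C; then 1, −78 °C to rt
Reagents that add atoms: none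
Why: SN2 alkylation of the lithium ester enolate by the primary allylic bromide (ester enolate alkylation) should occur at the unsubstituted terminus and leave the E olefin untouched.

Step 2
Reactants: 4 tert-butyl (4E)-5,9-dimethyldeca-4,8-dienoate
Product: 6 tert-butyl (4E,8E)-5,9-dimethyl-10-oxodeca-4,8-dienoate, via allylic alcohol 5 (not isolated)
Conditions: SeO2 (cat.), t-BuOOH, salicylic acid (cat.), CH2Cl2, rt; then MnO2, CH2Cl2, rt
Reagents that add atoms: selenium dioxide O=[Se]=O; tert-butyl hydroperoxide CC(C)(C)OO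
Why: Selenium dioxide allylic oxidation (ene reaction, then 2,3-sigmatropic shift) should attack the E-methyl group of the more accessible terminal trisubstituted olefin to give the E allylic alcohol, which MnO2 oxidises chemoselectively to the enal.

Step 3
Reactants: 6 tert-butyl (4E,8E)-5,9-dimethyl-10-oxodeca-4,8-dienoate
Product: 7 tert-butyl (4E,8E)-5,9-dimethylundeca-4,8,10-trienoate
Conditions: Ph3PCH3Br, NaN(SiMe3)2, THF, 0 °C; then 6, −78 °C to 0 °C
Reagents that add atoms: methyltriphenylphosphonium bromide C[P+](c1ccccc1)(c1ccccc1)c1ccccc1.[Br-]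
Why: Wittig methylenation of the aldehyde by the non-stabilised ylide is far faster than attack on the tert-butyl ester and creates no stereogenic olefin.

Step 4
Reactants: 7 tert-butyl (4E,8E)-5,9-dimethylundeca-4,8,10-trienoate; 8 2-iodocyclohex-2-en-1-one
Product: 10 tert-butyl (4E,8E)-5,9-dimethyl-11-(6-oxocyclohex-1-en-1-yl)undeca-4,8-dienoate, via B-alkyl-9-BBN borane 9 (not isolated)
Conditions: 9-BBN, THF, 0 °C to rt; then 8, PdCl2(dppf) (cat.), AsPh3, Cs2CO3, DMF/THF/H2O, rt
Reagents that add atoms: none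
Why: 9-BBN should hydroborate only the monosubstituted terminal double bond of the diene in the anti-Markovnikov sense (trisubstituted olefins and ester are inert), and the primary alkylborane then undergoes B-alkyl Suzuki–Miyaura coupling with the α-iodoenone.

Step 5
Reactants: 10 tert-butyl (4E,8E)-5,9-dimethyl-11-(6-oxocyclohex-1-en-1-yl)undeca-4,8-dienoate
Product: 12 tert-butyl (4E,8E)-11-[(1R,2R)-1,2-dimethyl-6-oxocyclohexyl]-5,9-dimethylundeca-4,8-dienoate, via dimethylaluminium enolate 11 (not isolated)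
Conditions: Me3Al, CuTC (copper thiophene-2-carboxylate, cat.), (R)-BINOL-derived N,N-bis[(S)-1-phenylethyl]phosphoramidite (cat.), Et2O, −30 °C; then MeLi (1 equiv per aluminium), DMPU, MeI, −30 °C to 0 °C
Reagents that add atoms: trimethylaluminium C[Al](C)C; iodomethane CI
Why: Copper-catalysed asymmetric conjugate addition sets the ring CH–CH3 centre under control of the chiral phosphoramidite, and the aluminium enolate, activated as its lithium ate complex, should be C-methylated anti to the pseudoaxial β-methyl group (A1,2 strain with the side chain), so that the two ring methyl groups end up trans and the quaternary centre is fixed.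

Step 6
Reactants: 12 tert-butyl (4E,8E)-11-[(1R,2R)-1,2-dimethyl-6-oxocyclohexyl]-5,9-dimethylundeca-4,8-dienoate
Product: 13 tert-butyl (4E,8E)-11-[(1R,6R)-1,6-dimethyl-2-oxocyclohex-3-en-1-yl]-5,9-dimethylundeca-4,8-dienoate
Conditions: IBX, 4-methoxypyridine N-oxide, DMSO, rt
Reagents that add atoms: none
Why: IBX dehydrogenation of the ketone through its only possible enol (the other α-carbon is quaternary) should give the enone, and the quaternary centre also blocks over-oxidation to a phenol.

Step 7
Reactants: 13 tert-butyl (4E,8E)-11-[(1R,6R)-1,6-dimethyl-2-oxocyclohex-3-en-1-yl]-5,9-dimethylundeca-4,8-dienoate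
Product: 14 tert-butyl (4E,8E)-11-[(1R,6R)-2-hydroxy-1,2,6-trimethylcyclohex-3-en-1-yl]-5,9-dimethylundeca-4,8-dienoate (both carbinol epimers)
Conditions: MeLi, CeCl3, THF, −78 °C
Reagents that add atoms: methyllithium [Li]C
Why: The organocerium reagent should add 1,2 to the hindered, non-enolisable enone without touching the tert-butyl ester at −78 °C, and the configuration of the new carbinol centre is irrelevant because it is lost in step 8.

Step 8
Reactants: 14 tert-butyl (4E,8E)-11-[(1R,6R)-2-hydroxy-1,2,6-trimethylcyclohex-3-en-1-yl]-5,9-dimethylundeca-4,8-dienoate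
Product: 15 tert-butyl (4E,8E)-5,9-dimethyl-11-[(1R,6R)-1,2,6-trimethyl-4-oxocyclohex-2-en-1-yl]undeca-4,8-dienoate
Conditions: pyridinium chlorochromate (C5H5NH)[CrO3Cl], NaOAc, 4 Å molecular sieves, CH2Cl2, rt
Reagents that add atoms: pyridinium chlorochromate [O-][Cr](=O)(=O)Cl.c1cc[nH+]cc1
Why: Oxidative 1,3-transposition of the tertiary allylic alcohol (Babler–Dauben oxidation) through 3,3-sigmatropic shift of the chromate ester and oxidation of the resulting secondary chromate should give the β-methyl enone of ring A.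

Step 9
Reactants: 15 tert-butyl (4E,8E)-5,9-dimethyl-11-[(1R,6R)-1,2,6-trimethyl-4-oxocyclohex-2-en-1-yl]undeca-4,8-dienoate
Product: 17 (4E,8E)-5,9-dimethyl-11-[(1R,6R)-1,2,6-trimethyl-4-oxocyclohex-2-en-1-yl]undeca-4,8-dienoic acid, via trimethylsilyl ester 16 (not isolated)
Conditions: Me3SiOTf, 2,6-lutidine, CH2Cl2, 0 °C; then aqueous work-up (pH 4)
Reagents that add atoms: none
Why: Silyl triflate-mediated cleavage of the tert-butyl ester (loss of 2-methylpropene under lutidine buffering) avoids protic acid that could protonate the trisubstituted olefins, and the silyl ester is hydrolysed on work-up.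

Step 10
Reactants: 17 (4E,8E)-5,9-dimethyl-11-[(1R,6R)-1,2,6-trimethyl-4-oxocyclohex-2-en-1-yl]undeca-4,8-dienoic acid; 18 Meldrum's acid (2,2-dimethyl-1,3-dioxane-4,6-dione); 19 (tributylstannyl)methanol
Product: 21 (tributylstannyl)methyl (6E,10E)-7,11-dimethyl-3-oxo-13-[(1R,6R)-1,2,6-trimethyl-4-oxocyclohex-2-en-1-yl]trideca-6,10-dienoate, via acyl Meldrum's acid 20 (not isolated)
Conditions: 18, DCC, DMAP, CH2Cl2, 0 °C to rt; then 19, toluene, 90 °C
Reagents that add atoms: none
Why: C-acylation of Meldrum's acid by the carbodiimide-activated acid, then thermolysis to an acylketene (loss of acetone and CO2) that is trapped by the stannyl alcohol, should give the β-keto ester under neutral conditions that spare the enone.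

Step 11
Reactants: 21 (tributylstannyl)methyl (6E,10E)-7,11-dimethyl-3-oxo-13-[(1R,6R)-1,2,6-trimethyl-4-oxocyclohex-2-en-1-yl]trideca-6,10-dienoate
Product: 23 (tributylstannyl)methyl (2Z,6E,10E)-7,11-dimethyl-3-(trifluoromethanesulfonyloxy)-13-[(1R,6R)-1,2,6-trimethyl-4-oxocyclohex-2-en-1-yl]trideca-2,6,10-trienoate, via sodium enolate 22 (not isolated)
Conditions: NaH (1.05 equiv), THF, 0 °C; then PhNTf2, 0 °C to rt
Reagents that add atoms: N-phenylbis(trifluoromethanesulfonimide) O=S(=O)(N(c1ccccc1)S(=O)(=O)C(F)(F)F)C(F)(F)F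
Why: The chelated sodium enolate of the β-keto ester is Z-configured and should be O-sulfonylated with retention (enol triflate formation), placing the triflate cis to the ester, while the far less acidic ring enone is not deprotonated by one equivalent of NaH.

Step 12
Reactants: 23 (tributylstannyl)methyl (2Z,6E,10E)-7,11-dimethyl-3-(trifluoromethanesulfonyloxy)-13-[(1R,6R)-1,2,6-trimethyl-4-oxocyclohex-2-en-1-yl]trideca-2,6,10-trienoate
Product: 24 cyclolinteinone, 4-{(3E,7E)-4,8-dimethyl-10-[(1R,6R)-1,2,6-trimethyl-4-oxocyclohex-2-en-1-yl]deca-3,7-dien-1-yl}furan-2(5H)-one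
Conditions: Pd2(dba)3 (5 mol%), AsPh3 (40 mol%), CuI (20 mol%), LiCl (3 equiv), NMP, 60 °C, 0.005 M
Reagents that add atoms: none
Why: Zerovalent palladium inserts into the C4–OTf bond of the β-triflyloxy enoate, the tin-bound C5H2 group is passed on (via copper, helped by its α-oxygen) to the neighbouring palladium, and reductive elimination from the six-membered palladacycle (Pd, C4, C3, C2, O1, C5) forms the C4–C5 bond (intramolecular Stille coupling). The closest known reactions are the Stille coupling of enol triflates with (hydroxymethyl)- and (acyloxymethyl)tributylstannanes and Stille ring closures of tethered vinyl triflates. Ring B is closed as a five-membered lactone by a C(sp2)–C(sp3) bond between the enoate β-carbon and the O-bound methylene, with the C3=C4 double bond endocyclic and conjugated as in the target. No stereocentre is created, and the two in ring A are remote and untouched. The step needs palladium cis to the ester at C4, secured by the Z geometry from step 11, and transfer of the oxygenated CH2 rather than butyl, secured by the α-oxygen and the intramolecular delivery; high dilution suppresses dimerisation. The ester must reach its s-cis rotamer, which should be accessible at 60 °C.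

**Compound list**

1 | geranyl bromide, (2E)-1-bromo-3,7-dimethylocta-2,6-diene | CC(C)=CCC/C(C)=C/CBr | starting material
2 | tert-butyl acetate | CC(=O)OC(C)(C)C | starting material
3 | lithium enolate of tert-butyl acetate (not isolated) | C=C([O-])OC(C)(C)C.[Li+] | intermediate
4 | tert-butyl (4E)-5,9-dimethyldeca-4,8-dienoate | CC(C)=CCC/C(C)=C/CCC(=O)OC(C)(C)C | intermediate
5 | tert-butyl (4E,8E)-10-hydroxy-5,9-dimethyldeca-4,8-dienoate (not isolated) | OC/C(C)=C/CC/C(C)=C/CCC(=O)OC(C)(C)C | intermediate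
6 | tert-butyl (4E,8E)-5,9-dimethyl-10-oxodeca-4,8-dienoate | O=C/C(C)=C/CC/C(C)=C/CCC(=O)OC(C)(C)C | intermediate
7 | tert-butyl (4E,8E)-5,9-dimethylundeca-4,8,10-trienoate | C=C/C(C)=C/CC/C(C)=C/CCC(=O)OC(C)(C)C | intermediate
8 | 2-iodocyclohex-2-en-1-one | O=C1CCCC=C1I | starting material
9 | tert-butyl (4E,8E)-11-(9-borabicyclo[3.3.1]nonan-9-yl)-5,9-dimethylundeca-4,8-dienoate (not isolated) | B1(C2CCCC1CCC2)CC/C(C)=C/CC/C(C)=C/CCC(=O)OC(C)(C)C | intermediate
10 | tert-butyl (4E,8E)-5,9-dimethyl-11-(6-oxocyclohex-1-en-1-yl)undeca-4,8-dienoate | O=C1CCCC=C1CC/C(C)=C/CC/C(C)=C/CCC(=O)OC(C)(C)C | intermediate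
11 | tert-butyl (4E,8E)-11-[(6R)-2-(dimethylalumanyloxy)-6-methylcyclohex-1-en-1-yl]-5,9-dimethylundeca-4,8-dienoate (not isolated) | C[Al](C)OC1=C(CC/C(C)=C/CC/C(C)=C/CCC(=O)OC(C)(C)C)[C@H](C)CCC1 | intermediate
12 | tert-butyl (4E,8E)-11-[(1R,2R)-1,2-dimethyl-6-oxocyclohexyl]-5,9-dimethylundeca-4,8-dienoate | O=C1CCC[C@@H](C)[C@@]1(C)CC/C(C)=C/CC/C(C)=C/CCC(=O)OC(C)(C)C | intermediate
13 | tert-butyl (4E,8E)-11-[(1R,6R)-1,6-dimethyl-2-oxocyclohex-3-en-1-yl]-5,9-dimethylundeca-4,8-dienoate | O=C1C=CC[C@@H](C)[C@@]1(C)CC/C(C)=C/CC/C(C)=C/CCC(=O)OC(C)(C)C | intermediate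
14 | tert-butyl (4E,8E)-11-[(1R,6R)-2-hydroxy-1,2,6-trimethylcyclohex-3-en-1-yl]-5,9-dimethylundeca-4,8-dienoate (carbinol centre undefined, both epimers) | CC1(O)C=CC[C@@H](C)[C@@]1(C)CC/C(C)=C/CC/C(C)=C/CCC(=O)OC(C)(C)C | intermediate
15 | tert-butyl (4E,8E)-5,9-dimethyl-11-[(1R,6R)-1,2,6-trimethyl-4-oxocyclohex-2-en-1-yl]undeca-4,8-dienoate | CC1=CC(=O)C[C@@H](C)[C@@]1(C)CC/C(C)=C/CC/C(C)=C/CCC(=O)OC(C)(C)C | intermediate
16 | trimethylsilyl (4E,8E)-5,9-dimethyl-11-[(1R,6R)-1,2,6-trimethyl-4-oxocyclohex-2-en-1-yl]undeca-4,8-dienoate (not isolated) | CC1=CC(=O)C[C@@H](C)[C@@]1(C)CC/C(C)=C/CC/C(C)=C/CCC(=O)O[Si](C)(C)C | intermediate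
17 | (4E,8E)-5,9-dimethyl-11-[(1R,6R)-1,2,6-trimethyl-4-oxocyclohex-2-en-1-yl]undeca-4,8-dienoic acid | CC1=CC(=O)C[C@@H](C)[C@@]1(C)CC/C(C)=C/CC/C(C)=C/CCC(=O)O | intermediate
18 | Meldrum's acid, 2,2-dimethyl-1,3-dioxane-4,6-dione | CC1(C)OC(=O)CC(=O)O1 | starting material
19 | (tributylstannyl)methanol | CCCC[Sn](CCCC)(CCCC)CO | starting material
20 | 5-{(4E,8E)-1-hydroxy-5,9-dimethyl-11-[(1R,6R)-1,2,6-trimethyl-4-oxocyclohex-2-en-1-yl]undeca-4,8-dien-1-ylidene}-2,2-dimethyl-1,3-dioxane-4,6-dione (acyl Meldrum's acid, not isolated) | CC1=CC(=O)C[C@@H](C)[C@@]1(C)CC/C(C)=C/CC/C(C)=C/CCC(O)=C1C(=O)OC(C)(C)OC1=O | intermediate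
21 | (tributylstannyl)methyl (6E,10E)-7,11-dimethyl-3-oxo-13-[(1R,6R)-1,2,6-trimethyl-4-oxocyclohex-2-en-1-yl]trideca-6,10-dienoate | CC1=CC(=O)C[C@@H](C)[C@@]1(C)CC/C(C)=C/CC/C(C)=C/CCC(=O)CC(=O)OC[Sn](CCCC)(CCCC)CCCC | intermediate
22 | sodium (Z)-enolate of 21 (not isolated) | CC1=CC(=O)C[C@@H](C)[C@@]1(C)CC/C(C)=C/CC/C(C)=C/CC/C([O-])=C/C(=O)OC[Sn](CCCC)(CCCC)CCCC.[Na+] | intermediate
23 | (tributylstannyl)methyl (2Z,6E,10E)-7,11-dimethyl-3-(trifluoromethanesulfonyloxy)-13-[(1R,6R)-1,2,6-trimethyl-4-oxocyclohex-2-en-1-yl]trideca-2,6,10-trienoate | CC1=CC(=O)C[C@@H](C)[C@@]1(C)CC/C(C)=C/CC/C(C)=C/CC/C(OS(=O)(=O)C(F)(F)F)=C/C(=O)OC[Sn](CCCC)(CCCC)CCCC | intermediate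
24 | cyclolinteinone, 4-{(3E,7E)-4,8-dimethyl-10-[(1R,6R)-1,2,6-trimethyl-4-oxocyclohex-2-en-1-yl]deca-3,7-dien-1-yl}furan-2(5H)-one | CC1=CC(=O)C[C@@H](C)[C@@]1(C)CC/C(C)=C/CC/C(C)=C/CCC1=CC(=O)OC1 | target

**Step count.** Total: 12 steps. Longest linear sequence: 12 steps (from geranyl bromide 1).

**Steps most likely to fail, with fallbacks**

Step 12 (Stille ring closure). Transmetalation through the ester tether may be slow because the ester has to reach its s-cis rotamer, so protodestannylation, butyl transfer or reduction of the triflate could take over. The fallback closes the same C4–C5 bond by a radical route, a nickel/photoredox decarboxylative vinylation; it sets out from acid 17 and comes back at 24. Acid 17 is converted into acyl Meldrum's acid 20 as in step 10, and 20 is heated with tert-butyl glycolate in toluene to give the 2-tert-butoxy-2-oxoethyl β-keto ester F1. NaH converts F1 into its sodium enolate F2, and PhNTf2 gives the Z-enol triflate F3. Me3SiOTf/2,6-lutidine converts F3 into the trimethylsilyl ester F4, which is hydrolysed on work-up to the carboxymethyl ester acid F5. Blue-light irradiation of F5 with Ir[dF(CF3)ppy]2(dtbbpy)PF6, NiCl2·glyme, 4,4'-di-tert-butyl-2,2'-bipyridine and Cs2CO3 in DMSO oxidises the carboxylate. The α-acyloxymethyl radical formed by loss of CO2 is captured by the vinylnickel species from the triflate, and reductive elimination should close ring B to 24.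

Step 5 (asymmetric methyl addition and enolate methylation). Facial discrimination in the methyl transfer to the α-substituted enone may be poor, or the aluminium enolate may be quenched by proton transfer or O-alkylation instead of C-methylation. The fallback sets the ring CH–CH3 centre by hydride instead of methyl delivery; it sets out from triene 7 and comes back at 12. Triene 7 is hydroborated as in step 4 (borane 9) and coupled with 2-iodo-3-methylcyclohex-2-en-1-one to give the tetrasubstituted enone F6. Copper hydride conjugate reduction (Cu(OAc)2, DTBM-SEGPHOS of the appropriate handedness, diethoxymethylsilane, toluene) gives the diethoxy(methyl)silyl enol ether F7 with the stereocentre set by the ligand. Bu4N[Ph3SiF2] and MeI then methylate the regiodefined enolate anti to the β-methyl group to give 12.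

Step 2 (allylic oxidation). The oxidation may fail to discriminate the terminal from the internal trisubstituted olefin and may run on past the aldehyde. The fallback makes the enal by olefin cross-metathesis instead of C–H oxidation; it sets out from 4 and comes back at 6. Ester 4 and excess methacrolein with the second-generation Grubbs catalyst (CH2Cl2, 40 °C) should exchange the less hindered terminal isopropylidene group for the E-configured 2-methylpropenal terminus with loss of 2-methylpropene. No new compound is made (F0).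

**Further compounds**

F1 | step 12 | 2-tert-butoxy-2-oxoethyl (6E,10E)-7,11-dimethyl-3-oxo-13-[(1R,6R)-1,2,6-trimethyl-4-oxocyclohex-2-en-1-yl]trideca-6,10-dienoate | CC1=CC(=O)C[C@@H](C)[C@@]1(C)CC/C(C)=C/CC/C(C)=C/CCC(=O)CC(=O)OCC(=O)OC(C)(C)C
F2 | step 12 | sodium (Z)-enolate of F1 | CC1=CC(=O)C[C@@H](C)[C@@]1(C)CC/C(C)=C/CC/C(C)=C/CC/C([O-])=C/C(=O)OCC(=O)OC(C)(C)C.[Na+]
F3 | step 12 | 2-tert-butoxy-2-oxoethyl (2Z,6E,10E)-7,11-dimethyl-3-(trifluoromethanesulfonyloxy)-13-[(1R,6R)-1,2,6-trimethyl-4-oxocyclohex-2-en-1-yl]trideca-2,6,10-trienoate | CC1=CC(=O)C[C@@H](C)[C@@]1(C)CC/C(C)=C/CC/C(C)=C/CC/C(OS(=O)(=O)C(F)(F)F)=C/C(=O)OCC(=O)OC(C)(C)C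
F4 | step 12 | trimethylsilyl ester of F5 | CC1=CC(=O)C[C@@H](C)[C@@]1(C)CC/C(C)=C/CC/C(C)=C/CC/C(OS(=O)(=O)C(F)(F)F)=C/C(=O)OCC(=O)O[Si](C)(C)C
F5 | step 12 | {[(2Z,6E,10E)-7,11-dimethyl-3-(trifluoromethanesulfonyloxy)-13-[(1R,6R)-1,2,6-trimethyl-4-oxocyclohex-2-en-1-yl]trideca-2,6,10-trienoyl]oxy}acetic acid | CC1=CC(=O)C[C@@H](C)[C@@]1(C)CC/C(C)=C/CC/C(C)=C/CC/C(OS(=O)(=O)C(F)(F)F)=C/C(=O)OCC(=O)O
F6 | step 5 | tert-butyl (4E,8E)-5,9-dimethyl-11-(2-methyl-6-oxocyclohex-1-en-1-yl)undeca-4,8-dienoate | O=C1CCCC(C)=C1CC/C(C)=C/CC/C(C)=C/CCC(=O)OC(C)(C)C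
F7 | step 5 | tert-butyl (4E,8E)-11-[(6R)-2-{[diethoxy(methyl)silyl]oxy}-6-methylcyclohex-1-en-1-yl]-5,9-dimethylundeca-4,8-dienoate | CCO[Si](C)(OCC)OC1=C(CC/C(C)=C/CC/C(C)=C/CCC(=O)OC(C)(C)C)[C@H](C)CCC1
F0 | step 2 | none | none
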